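**Plan**

1. Target numbering: C1 tertiary carbinol, C2 acetoxy, C3 benzoyloxy, C4=C5 alkene, C6 ketone, C7 exocyclic CH2; pyranosides keep sugar numbers.
2. Cuts: first the C4=C5 alkene (dehydration of a C4 carbinol), then the C4–C5 bond (aldol of a C6 methyl ketone onto a C4 aldehyde).
3. Enabling feature: in the cyclohexenone ring, C6 (ketone), C5 and C4 are the trace of a β-hydroxy ketone, and C4, C3, C2, C1, C6, C5 map onto C1 to C6 of a methyl hex-5-enopyranoside whose sugar C4 carries C7 as a branch.
4. Further back: enol ether from a 6-iodide; C7 benzoate and tertiary carbinol from a spiro-oxirane; oxirane from a 4-methylene-3-ol; methylene from a 4-ketone; 2-benzoate from trans-diaxial opening of a 2,3-anhydro-allopyranoside.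
5. Forward: the pyranose ring of 1 supplies every ring carbon, C7 comes from CH2Br2, the only carbocycle closes in step 13 and the enone appears in step 14.
6. Stereochemistry: C2 is the C3–O bond of epoxide 1 and is never touched; C3 comes from inversion at sugar C2 on epoxide opening; C1 comes from hydroxyl-directed epoxidation syn to O3.

Key step: step 13

Assumption: epoxide 1 is taken as a purchased compound; it is otherwise made from methyl α-D-glucopyranoside by benzylidenation, ditosylation and treatment with NaOMe.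

Step 1
Reactants: 1 methyl 2,3-anhydro-4,6-O-[(R)-benzylidene]-α-D-allopyranoside; 2 benzoic acid
Product: 3 methyl 2-O-benzoyl-4,6-O-benzylidene-α-D-altropyranoside
Conditions: PhCO2H (3 equiv), PhCO2Cs (0.5 equiv), DMF, 120 °C
Reagents that add atoms: benzoic acid (2), OC(=O)c1ccccc1
Why: Carboxylate opening of an epoxide under Fürst–Plattner control: in the benzylidene-locked chair the nucleophile must enter axially at C2, which inverts C2 (the future C3 benzoate centre of the target), leaves the C3–O bond untouched, and gives a trans-diaxial hydroxy ester that cannot undergo benzoyl migration.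

Step 2
Reactants: 3 methyl 2-O-benzoyl-4,6-O-benzylidene-α-D-altropyranoside
Product: 4 methyl 2-O-benzoyl-4,6-O-benzylidene-3-O-(tert-butyldimethylsilyl)-α-D-altropyranoside
Conditions: TBSOTf, 2,6-lutidine, CH2Cl2, 0 °C to rt
Reagents that add atoms: tert-butyldimethylsilyl triflate, CC(C)(C)[Si](C)(C)OS(=O)(=O)C(F)(F)F
Why: Silyl triflate silylation reaches the hindered axial 3-OH and masks it for the oxidation at C4 while staying removable beside esters.

Step 3
Reactants: 4 methyl 2-O-benzoyl-4,6-O-benzylidene-3-O-(tert-butyldimethylsilyl)-α-D-altropyranoside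
Product: 5 methyl 2-O-benzoyl-6-O-benzyl-3-O-(tert-butyldimethylsilyl)-α-D-altropyranoside
Conditions: Et3SiH, TfOH, 4 Å MS, CH2Cl2, −78 °C; aq. NaHCO3
Reagents that add atoms: none
Why: Regioselective reductive opening of a 4,6-O-benzylidene acetal with a silane and a Brønsted acid gives the 6-O-benzyl ether and the free 4-OH, and the low temperature should spare the silyl ether, the benzoate and the glycoside.

Step 4
Reactants: 5 methyl 2-O-benzoyl-6-O-benzyl-3-O-(tert-butyldimethylsilyl)-α-D-altropyranoside
Product: 6 methyl 2-O-benzoyl-6-O-benzyl-3-O-(tert-butyldimethylsilyl)-α-D-arabino-hexopyranosid-4-ulose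
Conditions: Dess–Martin periodinane, CH2Cl2, rt
Reagents that add atoms: none
Why: Dess–Martin oxidation of a secondary alcohol runs without base, so the ketone should form without β-elimination of the benzoate or of the benzyloxy group.

Step 5
Reactants: 6 methyl 2-O-benzoyl-6-O-benzyl-3-O-(tert-butyldimethylsilyl)-α-D-arabino-hexopyranosid-4-ulose
Product: 7 methyl 2-O-benzoyl-6-O-benzyl-3-O-(tert-butyldimethylsilyl)-4-deoxy-4-C-methylene-α-D-arabino-hexopyranoside
Conditions: CH2Br2, Zn, TiCl4, THF (preformed Lombardo reagent); CH2Cl2, 0 °C to rt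
Reagents that add atoms: dibromomethane, BrCBr
Why: Takai–Lombardo methylenation uses a non-basic titanium–zinc carbenoid that converts enolisable, flanked ketones into methylene compounds and leaves esters alone.

Step 6
Reactants: 7 methyl 2-O-benzoyl-6-O-benzyl-3-O-(tert-butyldimethylsilyl)-4-deoxy-4-C-methylene-α-D-arabino-hexopyranoside
Product: 8 methyl 2-O-benzoyl-6-O-benzyl-4-deoxy-4-C-methylene-α-D-arabino-hexopyranoside
Conditions: HF·pyridine, pyridine/THF, 0 °C to rt
Reagents that add atoms: none
Why: Fluoride cleavage of the silyl ether under pyridine-buffered conditions frees the allylic 3-OH without benzoyl migration or allylic rearrangement.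

Step 7
Reactants: 8 methyl 2-O-benzoyl-6-O-benzyl-4-deoxy-4-C-methylene-α-D-arabino-hexopyranoside
Product: 9 methyl 4,4'-anhydro-2-O-benzoyl-6-O-benzyl-4-C-(hydroxymethyl)-α-D-altropyranoside (spiro-oxirane at C4 with its oxygen cis to O3)
Conditions: VO(acac)2 (5 mol%), t-BuOOH (anhydrous, in decane), CH2Cl2, 0 °C to rt
Reagents that add atoms: tert-butyl hydroperoxide, CC(C)(C)OO
Why: Vanadium-catalysed hydroxyl-directed epoxidation (Sharpless–Michaelson) transfers oxygen within a vanadate ester of O3, so the oxirane oxygen should enter the alkene face syn to O3, which sets sugar C4 (C1 of the target) with oxygen cis to O3 and the CH2 group cis to the C2 benzoate.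

Step 8
Reactants: 9 methyl 4,4'-anhydro-2-O-benzoyl-6-O-benzyl-4-C-(hydroxymethyl)-α-D-altropyranoside
Product: 10 methyl 3-O-acetyl-4,4'-anhydro-2-O-benzoyl-6-O-benzyl-4-C-(hydroxymethyl)-α-D-altropyranoside
Conditions: Ac2O, pyridine, DMAP (cat.), CH2Cl2, rt
Reagents that add atoms: acetic anhydride, CC(=O)OC(C)=O
Why: DMAP-catalysed acetylation of the only free hydroxyl; the oxirane is stable to pyridine.

Step 9
Reactants: 10 methyl 3-O-acetyl-4,4'-anhydro-2-O-benzoyl-6-O-benzyl-4-C-(hydroxymethyl)-α-D-altropyranoside; 2 benzoic acid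
Product: 11 methyl 3-O-acetyl-2-O-benzoyl-4-C-(benzoyloxymethyl)-6-O-benzyl-α-D-altropyranoside
Conditions: PhCO2H (2 equiv), PhCO2Cs (1 equiv), DMF, 80 °C
Reagents that add atoms: benzoic acid (2), OC(=O)c1ccccc1
Why: SN2 opening of a 2,2-disubstituted oxirane by a carboxylate occurs at the unhindered CH2 terminus, which leaves the C4–O bond and its configuration intact and gives the tertiary alcohol with the primary benzoate; acyl transfer to a tertiary hydroxyl is thermodynamically disfavoured.

Step 10
Reactants: 11 methyl 3-O-acetyl-2-O-benzoyl-4-C-(benzoyloxymethyl)-6-O-benzyl-α-D-altropyranoside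
Product: 12 methyl 3-O-acetyl-2-O-benzoyl-4-C-(benzoyloxymethyl)-α-D-altropyranoside
Conditions: H2 (1 atm), Pd/C, EtOAc, rt
Reagents that add atoms: none
Why: Hydrogenolysis of the benzyl ether over palladium on carbon; the benzoates, the acetate and the tertiary alcohol are inert and no alkene is present at this stage.

Step 11
Reactants: 12 methyl 3-O-acetyl-2-O-benzoyl-4-C-(benzoyloxymethyl)-α-D-altropyranoside
Product: 13 methyl 3-O-acetyl-2-O-benzoyl-4-C-(benzoyloxymethyl)-6-deoxy-6-iodo-α-D-altropyranoside
Conditions: I2, PPh3, imidazole, toluene, 60 °C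
Reagents that add atoms: iodine, II
Why: Garegg–Samuelsson iodination (Appel type) is selective for the primary hydroxyl because the tertiary carbinol cannot be displaced through an alkoxyphosphonium salt.

Step 12
Reactants: 13 methyl 3-O-acetyl-2-O-benzoyl-4-C-(benzoyloxymethyl)-6-deoxy-6-iodo-α-D-altropyranoside
Product: 14 methyl 3-O-acetyl-2-O-benzoyl-4-C-(benzoyloxymethyl)-6-deoxy-α-D-arabino-hex-5-enopyranoside
Conditions: AgF, pyridine, rt, dark
Reagents that add atoms: none
Why: Silver fluoride-mediated dehydroiodination is the classical ester-compatible route from 6-deoxy-6-iodopyranosides to hex-5-enopyranosides, with C5–H as the only β-hydrogen.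

Step 13
Reactants: 14 methyl 3-O-acetyl-2-O-benzoyl-4-C-(benzoyloxymethyl)-6-deoxy-α-D-arabino-hex-5-enopyranoside
Product: 16 [(1S,2S,3R,4R)-2-acetoxy-3-benzoyloxy-1,4-dihydroxy-6-oxocyclohexyl]methyl benzoate, via open-chain mercurio keto-aldehyde 15 (not isolated)
Conditions: Hg(OCOCF3)2 (5 mol%), acetone/H2O (2:1), rt
Reagents that add atoms: water, O
Why: Divalent mercury adds to C6 of the exocyclic enol ether and water to C5, the hemiketal opens, and the hemiacetal at the former anomeric carbon loses methanol to give the open-chain aldehyde with an α-mercurio methyl ketone (15). The mercury enolate then attacks the aldehyde in an intramolecular aldol that forms the C4–C5 bond of the target (sugar C1–C6) and releases the mercury salt for the next turnover; this is the Ferrier carbocyclization of hex-5-enopyranosides under catalytic Hg(OCOCF3)2. The cyclohexanone, the only ring formed, closes in the 6-(enolendo)-exo-trig mode. The new carbinol at C4 should arise through a chair-like transition state and is expected trans to the C2 acetoxy group (the usual 1,3-trans relation to the pyranoside C3 substituent), but its configuration is immaterial because the centre is removed in step 14. The step needs the enol ether to react in preference to three esters and the three existing stereocentres to survive: the medium is near neutral, C1 is fully substituted, C2 has no carbonyl neighbour, and aldol closure should outpace enolisation of the aldehyde at C3. Lactol formation between the free tertiary hydroxyl and the aldehyde is reversible and should only store the intermediate.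

Step 14
Reactants: 16 [(1S,2S,3R,4R)-2-acetoxy-3-benzoyloxy-1,4-dihydroxy-6-oxocyclohexyl]methyl benzoate
Product: 18 2-O-acetylzeylenone, via C4 mesylate 17 (not isolated)
Conditions: MsCl (1.2 equiv), Et3N, CH2Cl2, −20 to 0 °C
Reagents that add atoms: none
Why: Mesylation of the secondary β-hydroxyl followed by E1cB elimination through the C5 enolate (the only enolisable position, since C1 is quaternary) gives the conjugated enone, and the hindered tertiary hydroxyl is expected to stay free at low temperature.

**Compound list**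

1 | methyl 2,3-anhydro-4,6-O-[(R)-benzylidene]-α-D-allopyranoside | CO[C@H]1O[C@@H]2CO[C@@H](c3ccccc3)O[C@H]2[C@H]4O[C@H]41 | starting material
2 | benzoic acid | OC(=O)c1ccccc1 | starting material
3 | methyl 2-O-benzoyl-4,6-O-benzylidene-α-D-altropyranoside | CO[C@H]1O[C@@H]2CO[C@@H](c3ccccc3)O[C@H]2[C@@H](O)[C@@H]1OC(=O)c1ccccc1 | intermediate
4 | methyl 2-O-benzoyl-4,6-O-benzylidene-3-O-(tert-butyldimethylsilyl)-α-D-altropyranoside | CO[C@H]1O[C@@H]2CO[C@@H](c3ccccc3)O[C@H]2[C@@H](O[Si](C)(C)C(C)(C)C)[C@@H]1OC(=O)c1ccccc1 | intermediate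
5 | methyl 2-O-benzoyl-6-O-benzyl-3-O-(tert-butyldimethylsilyl)-α-D-altropyranoside | CO[C@H]1O[C@H](COCc2ccccc2)[C@@H](O)[C@@H](O[Si](C)(C)C(C)(C)C)[C@@H]1OC(=O)c1ccccc1 | intermediate
6 | methyl 2-O-benzoyl-6-O-benzyl-3-O-(tert-butyldimethylsilyl)-α-D-arabino-hexopyranosid-4-ulose | CO[C@H]1O[C@H](COCc2ccccc2)C(=O)[C@@H](O[Si](C)(C)C(C)(C)C)[C@@H]1OC(=O)c1ccccc1 | intermediate
7 | methyl 2-O-benzoyl-6-O-benzyl-3-O-(tert-butyldimethylsilyl)-4-deoxy-4-C-methylene-α-D-arabino-hexopyranoside | CO[C@H]1O[C@H](COCc2ccccc2)C(=C)[C@@H](O[Si](C)(C)C(C)(C)C)[C@@H]1OC(=O)c1ccccc1 | intermediate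
8 | methyl 2-O-benzoyl-6-O-benzyl-4-deoxy-4-C-methylene-α-D-arabino-hexopyranoside | CO[C@H]1O[C@H](COCc2ccccc2)C(=C)[C@@H](O)[C@@H]1OC(=O)c1ccccc1 | intermediate
9 | methyl 4,4'-anhydro-2-O-benzoyl-6-O-benzyl-4-C-(hydroxymethyl)-α-D-altropyranoside (spiro-oxirane, oxygen cis to O3) | CO[C@H]1O[C@H](COCc2ccccc2)[C@]3(CO3)[C@@H](O)[C@@H]1OC(=O)c1ccccc1 | intermediate
10 | methyl 3-O-acetyl-4,4'-anhydro-2-O-benzoyl-6-O-benzyl-4-C-(hydroxymethyl)-α-D-altropyranoside | CO[C@H]1O[C@H](COCc2ccccc2)[C@]3(CO3)[C@@H](OC(C)=O)[C@@H]1OC(=O)c1ccccc1 | intermediate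
11 | methyl 3-O-acetyl-2-O-benzoyl-4-C-(benzoyloxymethyl)-6-O-benzyl-α-D-altropyranoside | CO[C@H]1O[C@H](COCc2ccccc2)[C@](O)(COC(=O)c2ccccc2)[C@@H](OC(C)=O)[C@@H]1OC(=O)c1ccccc1 | intermediate
12 | methyl 3-O-acetyl-2-O-benzoyl-4-C-(benzoyloxymethyl)-α-D-altropyranoside | CO[C@H]1O[C@H](CO)[C@](O)(COC(=O)c2ccccc2)[C@@H](OC(C)=O)[C@@H]1OC(=O)c1ccccc1 | intermediate
13 | methyl 3-O-acetyl-2-O-benzoyl-4-C-(benzoyloxymethyl)-6-deoxy-6-iodo-α-D-altropyranoside | CO[C@H]1O[C@H](CI)[C@](O)(COC(=O)c2ccccc2)[C@@H](OC(C)=O)[C@@H]1OC(=O)c1ccccc1 | intermediate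
14 | methyl 3-O-acetyl-2-O-benzoyl-4-C-(benzoyloxymethyl)-6-deoxy-α-D-arabino-hex-5-enopyranoside | CO[C@H]1OC(=C)[C@](O)(COC(=O)c2ccccc2)[C@@H](OC(C)=O)[C@@H]1OC(=O)c1ccccc1 | intermediate
15 | 3-O-acetyl-2-O-benzoyl-4-C-(benzoyloxymethyl)-6-deoxy-6-(trifluoroacetoxymercurio)-aldehydo-D-arabino-hexos-5-ulose | O=C[C@@H](OC(=O)c1ccccc1)[C@H](OC(C)=O)[C@@](O)(COC(=O)c1ccccc1)C(=O)C[Hg]OC(=O)C(F)(F)F | intermediate
16 | [(1S,2S,3R,4R)-2-acetoxy-3-benzoyloxy-1,4-dihydroxy-6-oxocyclohexyl]methyl benzoate (4-hydroxy-4,5-dihydro-2-O-acetylzeylenone) | CC(=O)O[C@H]1[C@H](OC(=O)c2ccccc2)[C@H](O)CC(=O)[C@]1(O)COC(=O)c1ccccc1 | intermediate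
17 | 4-O-methanesulfonate of 16 | CC(=O)O[C@H]1[C@H](OC(=O)c2ccccc2)[C@H](OS(C)(=O)=O)CC(=O)[C@]1(O)COC(=O)c1ccccc1 | intermediate
18 | 2-O-acetylzeylenone, [(1S,5R,6S)-6-acetoxy-5-benzoyloxy-1-hydroxy-2-oxocyclohex-3-en-1-yl]methyl benzoate | CC(=O)O[C@H]1[C@H](OC(=O)c2ccccc2)C=CC(=O)[C@]1(O)COC(=O)c1ccccc1 | target

**Step count and risks**

Total step count: 14. Longest linear sequence: 14 steps (from 1).

Most likely to fail are steps 1, 7 and 13.

Step 1 may suffer from slow, incomplete opening of the hindered oxirane by the weakly nucleophilic carboxylate, with loss of the acetal on prolonged heating. The fallback sets out from 1: hydrolytic trans-diaxial opening with KOH in H2O/DMSO at 100 °C should give methyl 4,6-O-benzylidene-α-D-altropyranoside F1. Benzoyl chloride (1.05 equiv) in pyridine/CH2Cl2 at −40 °C should then acylate the more accessible O2, since O3 is syn-axial to the anomeric methoxy group. This comes back to the route at 3.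

Step 7 may suffer from oxidation of the allylic alcohol to the enone in competition with oxygen transfer, or from erosion of facial selectivity if the hydroxyl lies close to the alkene plane in the reacting conformer. The fallback sets out from 8: directed dihydroxylation with OsO4 and TMEDA in CH2Cl2 at −78 °C (the allylic hydroxyl hydrogen-bonds to the osmium–diamine complex; work-up with aqueous NaHSO3) should give methyl 2-O-benzoyl-6-O-benzyl-4-C-(hydroxymethyl)-α-D-altropyranoside F2 with the new tertiary hydroxyl cis to O3. Benzoyl chloride and 2,4,6-collidine at −40 °C should acylate only the primary hydroxyl to give methyl 2-O-benzoyl-4-C-(benzoyloxymethyl)-6-O-benzyl-α-D-altropyranoside F3. Acetic anhydride in pyridine then acetylates the secondary 3-OH, which comes back to the route at 11.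

Step 13 may suffer from storage of the aldehyde as a five-membered lactol with the free tertiary hydroxyl, so that protodemercuration to the methyl ketone overtakes the aldol closure. The fallback sets out from 14: Et3SiOTf and 2,6-lutidine in CH2Cl2 at −78 °C should cap the tertiary hydroxyl to give methyl 3-O-acetyl-2-O-benzoyl-4-C-(benzoyloxymethyl)-6-deoxy-4-O-(triethylsilyl)-α-D-arabino-hex-5-enopyranoside F4. The same Hg(OCOCF3)2-catalysed carbocyclisation should then give the 1-O-triethylsilyl ether of ketol 16 F5. HF·pyridine removes the silyl group, which comes back to the route at 16.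

**Further compounds**

F1 | step 1 | methyl 4,6-O-benzylidene-α-D-altropyranoside | CO[C@H]1O[C@@H]2CO[C@@H](c3ccccc3)O[C@H]2[C@@H](O)[C@@H]1O
F2 | step 7 | methyl 2-O-benzoyl-6-O-benzyl-4-C-(hydroxymethyl)-α-D-altropyranoside | CO[C@H]1O[C@H](COCc2ccccc2)[C@](O)(CO)[C@@H](O)[C@@H]1OC(=O)c1ccccc1
F3 | step 7 | methyl 2-O-benzoyl-4-C-(benzoyloxymethyl)-6-O-benzyl-α-D-altropyranoside | CO[C@H]1O[C@H](COCc2ccccc2)[C@](O)(COC(=O)c2ccccc2)[C@@H](O)[C@@H]1OC(=O)c1ccccc1
F4 | step 13 | methyl 3-O-acetyl-2-O-benzoyl-4-C-(benzoyloxymethyl)-6-deoxy-4-O-(triethylsilyl)-α-D-arabino-hex-5-enopyranoside | CO[C@H]1OC(=C)[C@](O[Si](CC)(CC)CC)(COC(=O)c2ccccc2)[C@@H](OC(C)=O)[C@@H]1OC(=O)c1ccccc1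
F5 | step 13 | 1-O-triethylsilyl ether of ketol 16 | CC(=O)O[C@H]1[C@H](OC(=O)c2ccccc2)[C@H](O)CC(=O)[C@]1(O[Si](CC)(CC)CC)COC(=O)c1ccccc1
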